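Retrosynthesis (flavanone numbering, ring B primed): the three silyl-masked phenols (O5, O7, O3') are unmasked last; before that, ring C is opened at C4–C4a (aryl ketone back to a tertiary amide and an arene C–H), the ether is cut at O1–C2, the chain at C2–C3 (β-keto amide back to aryl ester and acetamide enolate), and the 4'-O–prenyl bond on the ring B ester.
Forward: ring B ester (4'-O-prenylation, 3'-O-silylation), then C2–C3 by crossed Claisen condensation, then the C2 carbinol, then ring A joined through O1–C2, then ring C closed through C4–C4a, then desilylation; rings A and B are bought, ring C is the only ring made.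
Stereochemistry: C2, the only stereocentre, is set as the (R)-carbinol by asymmetric transfer hydrogenation and turned into (S) by SN2 inversion in the Mitsunobu etherification; no later step breaks a bond at C2 or exposes the β-aryloxy carbonyl unit to base.
Enabling feature: ring A is a phloroglucinol ring in which C4a lies ortho to O1, ortho to O5 and para to O7, so three oxygen lone pairs converge on this one carbon, and the two carbons ortho to O1 are equivalent; it should therefore attack a tethered O-triflyl iminium ion (the amide activated by Tf2O) without Lewis or protic acid.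
This matters because the 4'-O-prenyl ether would not survive classical Friedel–Crafts acid, and the 4-alkoxybenzylic C2–O1 ether tolerates neither acid nor enolising base.
Key step: step 7

Remark: the (R,R)-configured transfer hydrogenation catalyst is assumed to give the (R)-carbinol, as it does with acetophenone. Abbreviations: TBS = tert-butyldimethylsilyl, TIPS = triisopropylsilyl, prenyl = 3-methylbut-2-en-1-yl.

Step 1
Reactants: 1 methyl 3,4-dihydroxybenzoate; 2 prenyl bromide (1-bromo-3-methylbut-2-ene)
Product: 3 methyl 3-hydroxy-4-(prenyloxy)benzoate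
Conditions: K2CO3 (1.0 equiv), DMF, 0 °C → rt
Reagents that add atoms: none
Why: Williamson ether synthesis in which the 4-hydroxyl, para to the ester and therefore the more acidic of the two, is the one deprotonated by a single equivalent of base and alkylated on oxygen.

Step 2
Reactants: 3 methyl 3-hydroxy-4-(prenyloxy)benzoate
Product: 4 methyl 4-(prenyloxy)-3-(triisopropylsilyloxy)benzoate
Conditions: TIPSCl, imidazole, DMF, rt
Reagents that add atoms: triisopropylsilyl chloride, CC(C)[Si](Cl)(C(C)C)C(C)C
Why: imidazole-promoted O-silylation of the remaining phenol, the bulky triisopropylsilyl ether being chosen because it should withstand the enolate and lithium methoxide of step 3 yet fall to fluoride in step 8.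

Step 3
Reactants: 4 methyl 4-(prenyloxy)-3-(triisopropylsilyloxy)benzoate; 5 N,N-dimethylacetamide
Product: 7 N,N-dimethyl-3-oxo-3-[4-(prenyloxy)-3-(triisopropylsilyloxy)phenyl]propanamide, via lithium amide enolate 6 (not isolated)
Conditions: 5 (2.2 equiv), LiN(i-Pr)2 (2.2 equiv), THF, −78 °C; then 4, −78 → 0 °C; aq NH4Cl
Reagents that add atoms: none
Why: crossed Claisen condensation of an amide enolate with a non-enolisable aryl ester, drawn to completion because the second equivalent of enolate deprotonates the β-keto amide as it forms.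

Step 4
Reactants: 7 N,N-dimethyl-3-oxo-3-[4-(prenyloxy)-3-(triisopropylsilyloxy)phenyl]propanamide
Product: 8 (R)-3-hydroxy-N,N-dimethyl-3-[4-(prenyloxy)-3-(triisopropylsilyloxy)phenyl]propanamide
Conditions: RuCl[(R,R)-TsDPEN](p-cymene) (1 mol %), HCO2H/Et3N (5:2), CH2Cl2, 30 °C
Reagents that add atoms: none
Why: Noyori–Ikariya asymmetric transfer hydrogenation of the aryl ketone, in which the catalyst sets the C2 stereocentre by delivering hydride to the carbonyl face that places the aryl group against the arene ligand, while the outer-sphere hydride transfer should leave the prenyl alkene and the silyl ether untouched.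

Step 5
Reactants: 9 phloroglucinol (benzene-1,3,5-triol)
Product: 10 3,5-bis(tert-butyldimethylsilyloxy)phenol
Conditions: TBSCl (2.0 equiv), imidazole, DMF, 0 °C
Reagents that add atoms: tert-butyldimethylsilyl chloride, CC(C)(C)[Si](C)(C)Cl
Why: statistical O-silylation of a threefold-symmetric triol, in which only the degree of silylation has to be controlled because all three hydroxyls are identical, the mono- and tris-ethers being separable and recyclable.

Step 6
Reactants: 8 (R)-3-hydroxy-N,N-dimethyl-3-[4-(prenyloxy)-3-(triisopropylsilyloxy)phenyl]propanamide; 10 3,5-bis(tert-butyldimethylsilyloxy)phenol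
Product: 11 (S)-3-[3,5-bis(tert-butyldimethylsilyloxy)phenoxy]-N,N-dimethyl-3-[4-(prenyloxy)-3-(triisopropylsilyloxy)phenyl]propanamide
Conditions: PPh3, DIAD, toluene, −20 → 0 °C
Reagents that add atoms: none
Why: Mitsunobu etherification, in which the phenoxide of 10 displaces the alkoxyphosphonium leaving group of 8 from the rear (SN2) so that (R)-C2 becomes (S)-C2, the apolar solvent and low temperature being chosen to suppress ionisation of the 4-alkoxybenzylic centre.

Step 7
Reactants: 11 (S)-3-[3,5-bis(tert-butyldimethylsilyloxy)phenoxy]-N,N-dimethyl-3-[4-(prenyloxy)-3-(triisopropylsilyloxy)phenyl]propanamide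
Product: 14 (S)-5,7-bis(tert-butyldimethylsilyloxy)-2-[4-(prenyloxy)-3-(triisopropylsilyloxy)phenyl]chroman-4-one, via O-triflyl iminium triflate 12 (not isolated), via cyclic iminium triflate 13 (not isolated)
Conditions: Tf2O (1.1 equiv), 2,6-di-tert-butyl-4-methylpyridine (2.5 equiv), CH2Cl2, −78 → 0 °C; then aq NaHCO3, THF, 0 °C → rt
Reagents that add atoms: water, O
Why: Triflic anhydride sulfonylates the amide oxygen of 11 to give the O-triflyl iminium ion 12, a Vilsmeier-type carbon electrophile; the ring A carbon ortho to the ether oxygen attacks it, triflate leaves, the hindered pyridine takes the aryl proton, and the vinylogous iminium ion 13 is hydrolysed by the bicarbonate wash to the C4 ketone. The closest known reaction type is the Vilsmeier–Haack acylation of electron-rich arenes by triflic-anhydride-activated tertiary amides, the carbocyclic counterpart of the Bischler–Napieralski cyclisation. Ring C closes in the 6-exo-trig mode, by attack on the iminium carbon with the C=N bond outside the new six-membered ring. No new stereocentre is formed and none of the four bonds at C2 is touched, so the (S) configuration of 11 should be carried over unchanged. The step must select the ring A C–H over the ring B C–H para to the silyloxy group (which would close an indanone), over the prenyl alkene, and over β-elimination of the aryloxide. This should be secured because three oxygen donors (O1 ortho, O5 ortho, O7 para) converge on the attacked carbon against one for ring B, the two carbons ortho to the ether oxygen are interchangeable by rotation about the O–aryl bond while the carbon between the silyloxy groups cannot reach the tether, and a weak, non-nucleophilic base at low temperature leaves neither free acid to cleave the prenyl ether nor a base able to enolise the activated amide.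

Step 8
Reactants: 14 (S)-5,7-bis(tert-butyldimethylsilyloxy)-2-[4-(prenyloxy)-3-(triisopropylsilyloxy)phenyl]chroman-4-one
Product: 15 Monotesone A, (S)-5,7-dihydroxy-2-[3-hydroxy-4-(prenyloxy)phenyl]chroman-4-one
Conditions: Bu4NF/AcOH (1:1, 3.5 equiv), THF, 0 °C → rt
Reagents that add atoms: none
Why: fluoride-induced cleavage of the three aryl silyl ethers, in which the acetic acid buffer keeps the freed phenols protonated so that the flavanone should not open to the chalcone by retro-oxa-Michael reaction and C2 stays (S), while fluoride leaves the prenyl ether alone.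

Compound list
1 | methyl 3,4-dihydroxybenzoate | COC(=O)c1ccc(O)c(O)c1 | starting material
2 | prenyl bromide (1-bromo-3-methylbut-2-ene) | CC(C)=CCBr | starting material
3 | methyl 3-hydroxy-4-[(3-methylbut-2-en-1-yl)oxy]benzoate | COC(=O)c1ccc(OCC=C(C)C)c(O)c1 | intermediate
4 | methyl 4-[(3-methylbut-2-en-1-yl)oxy]-3-[(triisopropylsilyl)oxy]benzoate | COC(=O)c1ccc(OCC=C(C)C)c(O[Si](C(C)C)(C(C)C)C(C)C)c1 | intermediate
5 | N,N-dimethylacetamide | CC(=O)N(C)C | starting material
6 | lithium 1-(dimethylamino)ethen-1-olate (lithium enolate of 5) | [Li+].C=C([O-])N(C)C | intermediate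
7 | N,N-dimethyl-3-{4-[(3-methylbut-2-en-1-yl)oxy]-3-[(triisopropylsilyl)oxy]phenyl}-3-oxopropanamide | CC(C)=CCOc1ccc(C(=O)CC(=O)N(C)C)cc1O[Si](C(C)C)(C(C)C)C(C)C | intermediate
8 | (R)-3-hydroxy-N,N-dimethyl-3-{4-[(3-methylbut-2-en-1-yl)oxy]-3-[(triisopropylsilyl)oxy]phenyl}propanamide | CC(C)=CCOc1ccc([C@@H](CC(=O)N(C)C)O)cc1O[Si](C(C)C)(C(C)C)C(C)C | intermediate
9 | phloroglucinol (benzene-1,3,5-triol) | Oc1cc(O)cc(O)c1 | starting material
10 | 3,5-bis[(tert-butyldimethylsilyl)oxy]phenol | Oc1cc(O[Si](C)(C)C(C)(C)C)cc(O[Si](C)(C)C(C)(C)C)c1 | intermediate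
11 | (S)-3-{3,5-bis[(tert-butyldimethylsilyl)oxy]phenoxy}-N,N-dimethyl-3-{4-[(3-methylbut-2-en-1-yl)oxy]-3-[(triisopropylsilyl)oxy]phenyl}propanamide | CC(C)=CCOc1ccc([C@H](CC(=O)N(C)C)Oc2cc(O[Si](C)(C)C(C)(C)C)cc(O[Si](C)(C)C(C)(C)C)c2)cc1O[Si](C(C)C)(C(C)C)C(C)C | intermediate
12 | O-triflyl iminium triflate of 11: N-{(3S)-3-{3,5-bis[(tert-butyldimethylsilyl)oxy]phenoxy}-3-{4-[(3-methylbut-2-en-1-yl)oxy]-3-[(triisopropylsilyl)oxy]phenyl}-1-[(trifluoromethylsulfonyl)oxy]propylidene}-N-methylmethanaminium trifluoromethanesulfonate | CC(C)=CCOc1ccc([C@H](CC(OS(=O)(=O)C(F)(F)F)=[N+](C)C)Oc2cc(O[Si](C)(C)C(C)(C)C)cc(O[Si](C)(C)C(C)(C)C)c2)cc1O[Si](C(C)C)(C(C)C)C(C)C.[O-]S(=O)(=O)C(F)(F)F | intermediate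
13 | cyclic iminium triflate: N-{(2S)-5,7-bis[(tert-butyldimethylsilyl)oxy]-2-{4-[(3-methylbut-2-en-1-yl)oxy]-3-[(triisopropylsilyl)oxy]phenyl}chroman-4-ylidene}-N-methylmethanaminium trifluoromethanesulfonate | CC(C)=CCOc1ccc([C@@H]2CC(=[N+](C)C)c3c(O[Si](C)(C)C(C)(C)C)cc(O[Si](C)(C)C(C)(C)C)cc3O2)cc1O[Si](C(C)C)(C(C)C)C(C)C.[O-]S(=O)(=O)C(F)(F)F | intermediate
14 | (S)-5,7-bis[(tert-butyldimethylsilyl)oxy]-2-{4-[(3-methylbut-2-en-1-yl)oxy]-3-[(triisopropylsilyl)oxy]phenyl}chroman-4-one | CC(C)=CCOc1ccc([C@@H]2CC(=O)c3c(O[Si](C)(C)C(C)(C)C)cc(O[Si](C)(C)C(C)(C)C)cc3O2)cc1O[Si](C(C)C)(C(C)C)C(C)C | intermediate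
15 | Monotesone A, (S)-5,7-dihydroxy-2-{3-hydroxy-4-[(3-methylbut-2-en-1-yl)oxy]phenyl}chroman-4-one | CC(C)=CCOc1ccc([C@@H]2CC(=O)c3c(O)cc(O)cc3O2)cc1O | target

Total step count: 8.
Longest linear sequence: 7 steps (steps 1, 2, 3, 4, 6, 7, 8 from methyl 3,4-dihydroxybenzoate); step 5 is a one-step side branch.

Steps most likely to fail

Step 7. The cationic conditions could cleave the prenyl ether, ionise or β-eliminate at the C2–O1 ether (loss of configuration), or leave the hindered iminium ion slow to hydrolyse. The fallback replaces the electrophilic C–H acylation by a Parham cyclisation of an aryllithium; it sets out from 8 and 10 and comes back at 14. Phenol 10 is brominated ortho to its hydroxyl (NBS, CH2Cl2, −78 °C; the carbon between the two silyloxy groups is shielded) to give 2-bromo-3,5-bis(tert-butyldimethylsilyloxy)phenol F1. Mitsunobu coupling of F1 with 8 (PPh3, DIAD, toluene, −20 °C) gives with inversion (S)-3-[2-bromo-3,5-bis(tert-butyldimethylsilyloxy)phenoxy]-N,N-dimethyl-3-[4-(prenyloxy)-3-(triisopropylsilyloxy)phenyl]propanamide F2. Treatment with t-BuLi (2 equiv) in THF at −95 °C should bring about bromine–lithium exchange and attack of the aryllithium on the tertiary amide; the lithium hemiaminal keeps the ketone masked until a cold AcOH quench releases 14.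

Step 6. The 4-alkoxybenzylic alkoxyphosphonium ion may ionise before it is displaced (erosion of enantiomeric purity), and dehydration to the cinnamamide may compete. The fallback forms the ether bond on an sp2 carbon and sets C2 afterwards by hydrogenation; it sets out from 7 and 10 and comes back at 11. Keto amide 7 is converted (TsCl, N-methylimidazole, Et3N, CH2Cl2) into the enol tosylate (Z)-3-(dimethylamino)-3-oxo-1-[4-(prenyloxy)-3-(triisopropylsilyloxy)phenyl]prop-1-en-1-yl 4-methylbenzenesulfonate F3. Addition–elimination with 10 (Cs2CO3, MeCN, rt) gives (Z)-3-[3,5-bis(tert-butyldimethylsilyloxy)phenoxy]-N,N-dimethyl-3-[4-(prenyloxy)-3-(triisopropylsilyloxy)phenyl]prop-2-enamide F4, used as a single geometric isomer. Asymmetric hydrogenation ([Rh(cod)2]BF4 with a chiral ferrocenyl bisphosphine of the Josiphos type, H2, CF3CH2OH/CH2Cl2) should reduce only the chelating enol ether alkene and give 11, the ligand antipode being chosen for (S).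

Step 1. Discrimination between the two catechol hydroxyls may be poor and double alkylation may compete. The fallback differentiates the two oxygens by silyl cleavage instead of selective alkylation; it sets out from 1 and comes back at 4. Exhaustive silylation (TIPSOTf, 2,6-lutidine, CH2Cl2) gives methyl 3,4-bis(triisopropylsilyloxy)benzoate F5. K2CO3 (1 equiv) in MeOH at 0 °C should cleave the silyl ether para to the ester, which is the better phenoxide leaving group and the site where a free phenoxide is most stable should the silyl group migrate, to give methyl 4-hydroxy-3-(triisopropylsilyloxy)benzoate F6. Mitsunobu alkylation of F6 with 3-methylbut-2-en-1-ol (PPh3, DIAD, THF) gives 4 directly.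

Further compounds
F1 | step 7 | 2-bromo-3,5-bis[(tert-butyldimethylsilyl)oxy]phenol | Oc1cc(O[Si](C)(C)C(C)(C)C)cc(O[Si](C)(C)C(C)(C)C)c1Br
F2 | step 7 | (S)-3-{2-bromo-3,5-bis[(tert-butyldimethylsilyl)oxy]phenoxy}-N,N-dimethyl-3-{4-[(3-methylbut-2-en-1-yl)oxy]-3-[(triisopropylsilyl)oxy]phenyl}propanamide | CC(C)=CCOc1ccc([C@H](CC(=O)N(C)C)Oc2cc(O[Si](C)(C)C(C)(C)C)cc(O[Si](C)(C)C(C)(C)C)c2Br)cc1O[Si](C(C)C)(C(C)C)C(C)C
F3 | step 6 | (Z)-3-(dimethylamino)-1-{4-[(3-methylbut-2-en-1-yl)oxy]-3-[(triisopropylsilyl)oxy]phenyl}-3-oxoprop-1-en-1-yl 4-methylbenzenesulfonate | CN(C)C(=O)/C=C(\OS(=O)(=O)c1ccc(C)cc1)c1ccc(OCC=C(C)C)c(O[Si](C(C)C)(C(C)C)C(C)C)c1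
F4 | step 6 | (Z)-3-{3,5-bis[(tert-butyldimethylsilyl)oxy]phenoxy}-N,N-dimethyl-3-{4-[(3-methylbut-2-en-1-yl)oxy]-3-[(triisopropylsilyl)oxy]phenyl}prop-2-enamide | CN(C)C(=O)/C=C(\Oc1cc(O[Si](C)(C)C(C)(C)C)cc(O[Si](C)(C)C(C)(C)C)c1)c1ccc(OCC=C(C)C)c(O[Si](C(C)C)(C(C)C)C(C)C)c1
F5 | step 1 | methyl 3,4-bis[(triisopropylsilyl)oxy]benzoate | COC(=O)c1ccc(O[Si](C(C)C)(C(C)C)C(C)C)c(O[Si](C(C)C)(C(C)C)C(C)C)c1
F6 | step 1 | methyl 4-hydroxy-3-[(triisopropylsilyl)oxy]benzoate | COC(=O)c1ccc(O)c(O[Si](C(C)C)(C(C)C)C(C)C)c1
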